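How much product stands in the ochre run at 130 min, and what is the order in starting material at the teal charge?

| flask | starting material | partner | product | time |
|---|---|---|---|---|
| teal | 0.500 M | 0.750 M |  |  |
| green | 0.500 M | 0.750 M | 0.150 M |  |
| amber | 1.50 M | 0.750 M |  |  |
| ochre | 1.50 M | 0.250 M |  | 130 min |

| teal run: time / min | teal run: [product] / M | green run: time / min | green run: [product] / M | amber run: time / min | amber run: [product] / M |
|---|---|---|---|---|---|
| 5.2 | 0.0212 | 5.2 | 0.1736 | 5.2 | 0.0412 |
| 8.2 | 0.0329 | 8.2 | 0.1819 | 8.2 | 0.0643 |
| 13 | 0.0484 | 13 | 0.1967 | 13 | 0.0985 |
| 21 | 0.0700 | 21 | 0.2202 | 21 | 0.1487 |
| 33 | 0.0945 | 33 | 0.2454 | 33 | 0.2045 |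
| 52 | 0.1225 | 52 | 0.2711 | 52 | 0.2694 |
| 82 | 0.1460 | 82 | 0.2957 | 82 | 0.3281 |
| 130 | 0.1569 | 130 | 0.3093 | 130 | 0.3744 |

(standard deviation of a reading: 0.002 M)

* the exponent of [starting material] in the starting rate at the charge of the teal run (at the point where two percent of the starting material have become product) (one fixed amount of product, the same in the runs compared)
* product in the ochre run at 130 min, as a share of the starting material charged

- Overall: starting material + partner -> product.
- Constant volume, constant temperature.
- The analysis sees a species whether free or bound.
- "The second partner" is partner.
- An order is taken over about fifteen percent of the charge, up and down.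

The readings look contradictory. The teal run flattens at c(product) = 0.1569 M, yet that product accounts for a third of the starting material charged and 20.9% of the partner. Added product changes nothing I can read: the green run makes 0.159 M by that time, against 0.1569 M in the teal run. So I read the flattening as a clock, not as an amount.

I freeze that clock as the lifetime, the last product made divided by the early rate. The teal run starts at 0.00408 M min⁻¹, which gives 38.5 min. The amber run starts at 0.00792 M min⁻¹ and gives 47.3 min, against 38.5 min in the teal run, although its product is 2.39 times the teal product. Between these two runs, the early rate rises 1.94 times for a charge ratio of 3.00, an average order of 0.605 over that span.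

The ochre run has the amber charge of starting material, so I use the amber lifetime. Its partner is the limiting reagent, which caps the yield at 16.7%. No run varies the partner, so its order is my assumption. I take order one from the overall equation. The early rate becomes 0.00264 M min⁻¹, and the amber lifetime gives 0.125 M, or 8.32%. With the teal lifetime of 38.5 min, the same rate gives 6.78%, so I commit to that span.

The forecast differs from mine: order 0.7 (0.58 to 0.82) and yield 14.5% (9.5% to 16.5%), on the ground that "Near-zero order would approach that cap by 130 min".

The flask gives order 0.79 and yield 7.72%, below the forecast's range.

    2 partner ⇌ reagent dimer, settled at all times (6.010 M⁻¹)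
    starting material + reagent dimer → product + partner (0.04854 M⁻¹ min⁻¹)
    2 starting material ⇌ idle substrate dimer, settled at all times (0.8660 M⁻¹)
    starting material → decomposed substrate (0.02400 min⁻¹)

The ochre yield of 7.72% stands above the 6.78% from the teal lifetime of 38.5 min and below the 8.32% from the amber lifetime of 47.3 min. The order is a separate matter. Starting material joins to idle substrate dimer, and that joining holds the apparent order in starting material early in the teal run at 0.79. The same run without that joining gives 1.1.

(The data stem from a simulated flask from invented constants; the scatter is artificial.)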